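**Plan**
- Cuts, in order: the O7–S bond (late sulfation), C4a–C5 (ring A), C8–C8a (ring C to a four-membered ring), then ring C back to a furan and C2–C1' back to an aryl Grignard reagent.
- Enabling feature: ring A bears oxygen on the contiguous carbons C5, C6 and C7 and a bare C8–H next to C8a. A squarate-derived 2,3-dialkoxycyclobutenone bound through its sp3 CH to C8a of a finished ring C holds these four carbons in order (C=O to C5, the two C–OR to C6 and C7, CH to C8).
- Forward order: ring B comes from 4-bromoanisole and ring C from furfural (Achmatowicz ring expansion, epoxide rearrangement). Stille coupling makes C8–C8a, and thermal ring expansion closes ring A last.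
- O7 is singled out at the end through its acidity: peracetate, thiolysis of the 7-acetate, sulfation, ammonolysis.
- Stereochemistry: the target is achiral. Every stereocentre on the way (carbinol, pyranone acetal, epoxide, cyclobutenone CH) is racemic or mixed and disappears on aromatisation.

Key step: step 11

Assumption: the target is taken as drawn, as the free hydrogen sulfate. Aryl hydrogen sulfates hydrolyse autocatalytically, so the group is carried as a salt and protonated only in the last cold work-up.
Remark: the four-membered ring carries isopropyl rather than methyl ethers, because they resist dealkylation by chloride at the 4-chlorocyclobutenone stage and still fall to BBr3.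

**Step 1**
Reactants: 1 4-bromoanisole; 2 furfural
Product: 4 (furan-2-yl)(4-methoxyphenyl)methanol (racemic), via 4-methoxyphenylmagnesium bromide 3 (not isolated)
Conditions: Mg, THF, reflux; 2, 0 °C; sat. aq NH4Cl
Reagents that add atoms: none
Why: Grignard addition to an aldehyde; the carbinol centre forms racemic, which is harmless because it becomes the sp2 carbon C2 in step 5.

**Step 2**
Reactants: 4 (furan-2-yl)(4-methoxyphenyl)methanol
Product: 5 6-hydroxy-2-(4-methoxyphenyl)-2H-pyran-3(6H)-one (diastereomer mixture)
Conditions: N-bromosuccinimide, NaHCO3, THF–H2O, 0 °C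
Reagents that add atoms: water, O
Why: Achmatowicz rearrangement, in which the furan (far more electron-rich than the anisole ring) is oxidatively hydrated to an ene-dione that closes through the carbinol oxygen; the anomeric centre forms as a mixture that is erased later.

**Step 3**
Reactants: 5 6-hydroxy-2-(4-methoxyphenyl)-2H-pyran-3(6H)-one
Product: 6 6-methoxy-2-(4-methoxyphenyl)-2H-pyran-3(6H)-one (diastereomer mixture)
Conditions: HC(OMe)3, BF3·OEt2 (cat.), CH2Cl2, 0 °C
Reagents that add atoms: trimethyl orthoformate, COC(OC)OC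
Why: Acid-catalysed acetalisation through the ring oxocarbenium ion masks the base-labile hemiacetal before the basic oxidation; the anomer mixture is carried on.

**Step 4**
Reactants: 6 6-methoxy-2-(4-methoxyphenyl)-2H-pyran-3(6H)-one
Product: 7 2-methoxy-4-(4-methoxyphenyl)-3,7-dioxabicyclo[4.1.0]heptan-5-one (the 4,5-epoxide of 6; diastereomer mixture)
Conditions: 30% H2O2, NaOH (cat.), MeOH, 0 °C
Reagents that add atoms: hydrogen peroxide, OO
Why: Weitz–Scheffer nucleophilic epoxidation of the enone, established on 6-alkoxy-2H-pyran-3(6H)-ones, brings C4 to the required oxidation level; attack anti to the 6-methoxy group is expected, but the epoxide centres do not survive step 5.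

**Step 5**
Reactants: 7 2-methoxy-4-(4-methoxyphenyl)-3,7-dioxabicyclo[4.1.0]heptan-5-one
Product: 8 3-hydroxy-2-(4-methoxyphenyl)-4H-pyran-4-one
Conditions: 1 M H2SO4, dioxane–H2O, reflux
Reagents that add atoms: none
Why: Acid-catalysed isomerisation of the α,β-epoxy ketone to the 3,4-dione, β-elimination of methanol from C6 and enolisation toward C2 (the maltol-type γ-pyrone synthesis) form ring C and remove all four stereocentres.

**Step 6**
Reactants: 8 3-hydroxy-2-(4-methoxyphenyl)-4H-pyran-4-one
Product: 9 3-methoxy-2-(4-methoxyphenyl)-4H-pyran-4-one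
Conditions: MeI, K2CO3, acetone, reflux
Reagents that add atoms: iodomethane, CI
Why: Williamson O-alkylation of the acidic enolic 3-hydroxyl, which has to be capped before a strong base is used.

**Step 7**
Reactants: 9 3-methoxy-2-(4-methoxyphenyl)-4H-pyran-4-one
Product: 11 3-methoxy-2-(4-methoxyphenyl)-6-(tributylstannyl)-4H-pyran-4-one, via 6-lithiopyranone 10 (not isolated)
Conditions: lithium 2,2,6,6-tetramethylpiperidide (from the amine and n-BuLi), THF, −78 °C, inverse addition, short contact; Bu3SnCl, −78 °C to 0 °C
Reagents that add atoms: tributyltin chloride, CCCC[Sn](Cl)(CCCC)CCCC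
Why: Deprotonative lithiation at the C–H next to the ring oxygen (the kinetic site known from C2 lithiation of chromones) followed by substitution at tin; the hindered amide, inverse addition and low temperature hold back C5 metalation and self-addition.

**Step 8**
Reactants: 12 diisopropyl squarate
Product: 13 4-hydroxy-2,3-diisopropoxycyclobut-2-en-1-one (racemic)
Conditions: LiAlH(OtBu)3, THF, −78 °C to −20 °C; H2O, neutral work-up
Reagents that add atoms: none
Why: Chemoselective 1,2-hydride addition to one of two equivalent carbonyl groups stops at the hydroxy ketone, because the remaining vinylogous ester is much less electrophilic; the new centre is racemic.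

**Step 9**
Reactants: 13 4-hydroxy-2,3-diisopropoxycyclobut-2-en-1-one
Product: 14 4-chloro-2,3-diisopropoxycyclobut-2-en-1-one (racemic)
Conditions: PPh3, Cl3CC(O)CCl3, CH2Cl2, −20 °C to 0 °C; short plug, used at once
Reagents that add atoms: hexachloroacetone, ClC(Cl)(Cl)C(=O)C(Cl)(Cl)Cl
Why: Appel-type deoxychlorination through the alkoxyphosphonium salt is neutral and is known to convert allylic alcohols without transposition, so the acid-triggered ionisation of C4–O is avoided; the centre stays racemic.

**Step 10**
Reactants: 11 3-methoxy-2-(4-methoxyphenyl)-6-(tributylstannyl)-4H-pyran-4-one; 14 4-chloro-2,3-diisopropoxycyclobut-2-en-1-one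
Product: 15 6-(2,3-diisopropoxy-4-oxocyclobut-2-en-1-yl)-3-methoxy-2-(4-methoxyphenyl)-4H-pyran-4-one (racemic)
Conditions: PdCl2(PhCN)2 (5 mol %), tris(2-furyl)phosphine (10 mol %), dioxane, 50 °C
Reagents that add atoms: none
Why: Stille coupling of a 4-chlorocyclobutenone with an alkenyl-type heteroaryl stannane, in which the η3-oxocyclobutenyl palladium intermediate should form the C–C bond at its unsubstituted CH terminus and keep the conjugated enone; the temperature stays below that of ring opening, and the racemic sp3 centre is lost in step 11.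

**Step 11**
Reactants: 15 6-(2,3-diisopropoxy-4-oxocyclobut-2-en-1-yl)-3-methoxy-2-(4-methoxyphenyl)-4H-pyran-4-one
Product: 18 5-hydroxy-6,7-diisopropoxy-3-methoxy-2-(4-methoxyphenyl)-4H-chromen-4-one, via inward dienylketene 16 (not isolated), via cyclohexadienone 17 (not isolated)
Conditions: toluene (0.02 M, dry, degassed), 110 °C, Ar
Reagents that add atoms: none
Why: Heating breaks the C1–C4 bond of the cyclobutenone by conrotatory 4π opening to a vinylketene conjugated with the C5=C6 bond of the pyranone, and the isomer 16 with the pyranone cis to the ketene undergoes disrotatory 6π electrocyclisation, the ketene carbon (future C5) bonding to pyranone C5 (future C4a). The dienone 17 holds its only sp3 hydrogen between two carbonyl groups and enolises at once, so ring A aromatises and the former ketene oxygen ends as the chelated 5-hydroxyl. The closest known reaction type is the thermal benzannulation of 4-aryl-, 4-heteroaryl- and 4-alkenylcyclobutenones to phenols, with the enol-ether double bond of the pyranone taking the place of the aryl or alkenyl π bond. Ring A closes in a six-atom, all-carbon electrocyclic mode and no stereocentre remains, since the racemic CH of 15 becomes C8–H and the transient centre C4a of 17 is lost on tautomerisation. Regiochemistry needs no steering, because the pyranone carbon bearing the small ring has only one carbon neighbour and the sequence C=O, C–OiPr, C–OiPr, CH is copied onto C5, C6, C7, C8. The selectivity required is torquoselectivity: the outward-opened ketene cannot close but reverts to 15 at this temperature, the acceptor character of the pyranone carbon lowers the cost of inward rotation, and dilution in dry toluene protects the ketene while irreversible aromatisation drains the equilibrium.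

**Step 12**
Reactants: 18 5-hydroxy-6,7-diisopropoxy-3-methoxy-2-(4-methoxyphenyl)-4H-chromen-4-one
Product: 20 2-(4-acetoxyphenyl)-4-oxo-4H-chromene-3,5,6,7-tetrayl tetraacetate (6-hydroxykaempferol pentaacetate), via 6-hydroxykaempferol 19 (not isolated)
Conditions: BBr3 (10 equiv), CH2Cl2, −78 °C to rt; MeOH, evaporate; Ac2O, pyridine, DMAP (cat.), rt, Ar
Reagents that add atoms: acetic anhydride, CC(=O)OC(C)=O
Why: Lewis-acid ether cleavage with BBr3 removes both methyl and both isopropyl groups, and the air-sensitive pentaphenol is peracetylated in the same flask, DMAP catalysis also esterifying the chelated 5-hydroxyl.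

**Step 13**
Reactants: 20 6-hydroxykaempferol pentaacetate
Product: 21 2-(4-acetoxyphenyl)-7-hydroxy-4-oxo-4H-chromene-3,5,6-triyl triacetate
Conditions: PhSH (1.1 equiv), imidazole (0.3 equiv), NMP, 0 °C to rt
Reagents that add atoms: none
Why: Chemoselective thiolysis of aryl acetates, established on peracetylated flavonols, removes the ester of the best leaving phenoxide, O7, which is para to C4a and conjugated with the C4 carbonyl; acetyl migration from the unconjugated, less acidic O6 to O7 is thermodynamically uphill.

**Step 14**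
Reactants: 21 2-(4-acetoxyphenyl)-7-hydroxy-4-oxo-4H-chromene-3,5,6-triyl triacetate
Product: 22 pyridinium 3,5,6-triacetoxy-2-(4-acetoxyphenyl)-4-oxo-4H-chromen-7-yl sulfate
Conditions: SO3·pyridine (3 equiv), pyridine, rt; precipitation with Et2O
Reagents that add atoms: sulfur trioxide–pyridine complex, [O-]S(=O)(=O)[n+]1ccccc1
Why: O-sulfation of a phenol with an amine–SO3 complex can only take place at the single free hydroxyl, and the mild base leaves the four acetates in place.

**Step 15**
Reactants: 22 pyridinium 3,5,6-triacetoxy-2-(4-acetoxyphenyl)-4-oxo-4H-chromen-7-yl sulfate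
Product: 24 3,5,6-trihydroxy-2-(4-hydroxyphenyl)-4-oxo-4H-chromen-7-yl hydrogen sulfate (CNP0164757.0), via ammonium 7-sulfate salt 23 (not isolated)
Conditions: NH3 (7 M in MeOH), 0 °C, Ar; evaporate; 1 M HCl (1 equiv), H2O, 0 °C; C18 desalting, lyophilisation
Reagents that add atoms: none
Why: Ammonolysis cleaves the four aryl acetates while the aryl sulfate monoanion is inert to base; exclusion of oxygen protects the 5,6-dihydroxyflavonol, and brief cold protonation releases the hydrogen sulfate.

**Compound list**
1 | 4-bromoanisole | COc1ccc(Br)cc1 | starting material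
2 | furfural | O=Cc1ccco1 | starting material
3 | 4-methoxyphenylmagnesium bromide | COc1ccc([Mg]Br)cc1 | intermediate
4 | (furan-2-yl)(4-methoxyphenyl)methanol (racemic) | COc1ccc(cc1)C(O)c1ccco1 | intermediate
5 | 6-hydroxy-2-(4-methoxyphenyl)-2H-pyran-3(6H)-one (diastereomer mixture) | COc1ccc(cc1)C1OC(O)C=CC1=O | intermediate
6 | 6-methoxy-2-(4-methoxyphenyl)-2H-pyran-3(6H)-one (diastereomer mixture) | COc1ccc(cc1)C1OC(OC)C=CC1=O | intermediate
7 | 2-methoxy-4-(4-methoxyphenyl)-3,7-dioxabicyclo[4.1.0]heptan-5-one (diastereomer mixture) | COc1ccc(cc1)C1OC(OC)C2OC2C1=O | intermediate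
8 | 3-hydroxy-2-(4-methoxyphenyl)-4H-pyran-4-one | COc1ccc(cc1)-c1occc(=O)c1O | intermediate
9 | 3-methoxy-2-(4-methoxyphenyl)-4H-pyran-4-one | COc1ccc(cc1)-c1occc(=O)c1OC | intermediate
10 | 6-lithio-3-methoxy-2-(4-methoxyphenyl)-4H-pyran-4-one | COc1ccc(cc1)-c1oc([Li])cc(=O)c1OC | intermediate
11 | 3-methoxy-2-(4-methoxyphenyl)-6-(tributylstannyl)-4H-pyran-4-one | COc1ccc(cc1)-c1oc(cc(=O)c1OC)[Sn](CCCC)(CCCC)CCCC | intermediate
12 | diisopropyl squarate (3,4-diisopropoxycyclobut-3-ene-1,2-dione) | CC(C)OC1=C(OC(C)C)C(=O)C1=O | starting material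
13 | 4-hydroxy-2,3-diisopropoxycyclobut-2-en-1-one (racemic) | CC(C)OC1=C(OC(C)C)C(O)C1=O | intermediate
14 | 4-chloro-2,3-diisopropoxycyclobut-2-en-1-one (racemic) | CC(C)OC1=C(OC(C)C)C(Cl)C1=O | intermediate
15 | 6-(2,3-diisopropoxy-4-oxocyclobut-2-en-1-yl)-3-methoxy-2-(4-methoxyphenyl)-4H-pyran-4-one (racemic) | COc1ccc(cc1)-c1oc(cc(=O)c1OC)C1C(OC(C)C)=C(OC(C)C)C1=O | intermediate
16 | 2,3-diisopropoxy-4-[5-methoxy-6-(4-methoxyphenyl)-4-oxo-4H-pyran-2-yl]buta-1,3-dien-1-one, ketene carbon and pyranone cis across C3=C4 | O=C=C(OC(C)C)/C(OC(C)C)=C\c1cc(=O)c(OC)c(-c2ccc(OC)cc2)o1 | intermediate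
17 | 6,7-diisopropoxy-3-methoxy-2-(4-methoxyphenyl)-4aH-chromene-4,5-dione (racemic) | COc1ccc(cc1)C1=C(OC)C(=O)C2C(=O)C(OC(C)C)=C(OC(C)C)C=C2O1 | intermediate
18 | 5-hydroxy-6,7-diisopropoxy-3-methoxy-2-(4-methoxyphenyl)-4H-chromen-4-one | COc1ccc(cc1)-c1oc2cc(OC(C)C)c(OC(C)C)c(O)c2c(=O)c1OC | intermediate
19 | 6-hydroxykaempferol (3,5,6,7-tetrahydroxy-2-(4-hydroxyphenyl)-4H-chromen-4-one) | Oc1ccc(cc1)-c1oc2cc(O)c(O)c(O)c2c(=O)c1O | intermediate
20 | 2-(4-acetoxyphenyl)-4-oxo-4H-chromene-3,5,6,7-tetrayl tetraacetate | CC(=O)Oc1ccc(cc1)-c1oc2cc(OC(C)=O)c(OC(C)=O)c(OC(C)=O)c2c(=O)c1OC(C)=O | intermediate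
21 | 2-(4-acetoxyphenyl)-7-hydroxy-4-oxo-4H-chromene-3,5,6-triyl triacetate | CC(=O)Oc1ccc(cc1)-c1oc2cc(O)c(OC(C)=O)c(OC(C)=O)c2c(=O)c1OC(C)=O | intermediate
22 | pyridinium 3,5,6-triacetoxy-2-(4-acetoxyphenyl)-4-oxo-4H-chromen-7-yl sulfate | CC(=O)Oc1ccc(cc1)-c1oc2cc(OS(=O)(=O)[O-])c(OC(C)=O)c(OC(C)=O)c2c(=O)c1OC(C)=O.c1cc[nH+]cc1 | intermediate
23 | ammonium 3,5,6-trihydroxy-2-(4-hydroxyphenyl)-4-oxo-4H-chromen-7-yl sulfate | [NH4+].[O-]S(=O)(=O)Oc1cc2oc(-c3ccc(O)cc3)c(O)c(=O)c2c(O)c1O | intermediate
24 | 3,5,6-trihydroxy-2-(4-hydroxyphenyl)-4-oxo-4H-chromen-7-yl hydrogen sulfate | O=c1c(O)c(-c2ccc(O)cc2)oc2cc(OS(=O)(=O)O)c(O)c(O)c12 | target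

**Step count**
Total step count: 15.
Longest linear sequence: 13 (steps 1–7 and 10–15). Steps 8 and 9 form the short convergent arm.

**Steps most likely to fail**

Step 11 (ring expansion).
- Risk: the four-membered ring may open mainly with the pyranone turning outward. The long-lived ketene could then be lost to dimerisation or to traces of nucleophiles before the productive isomer closes.
- Fallback: it sets out from 9 and 12 and uses a hydroxyl group on the sp3 carbon to dictate the sense of rotation.
- Compound 9 is lithiated as in step 7 to 10 and added to 12 at −78 °C. This should give 4-hydroxy-2,3-diisopropoxy-4-[5-methoxy-6-(4-methoxyphenyl)-4-oxo-4H-pyran-2-yl]cyclobut-2-en-1-one F1.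
- On heating in toluene under argon the hydroxyl rotates outward and forces the pyranone inward. The expected product is the hydroquinone 5,8-dihydroxy-6,7-diisopropoxy-3-methoxy-2-(4-methoxyphenyl)-4H-chromen-4-one F2.
- The unchelated 8-hydroxyl is triflated selectively (PhNTf2, K2CO3, THF) to 5-hydroxy-6,7-diisopropoxy-3-methoxy-2-(4-methoxyphenyl)-4-oxo-4H-chromen-8-yl trifluoromethanesulfonate F3.
- Palladium-catalysed formate reduction (Pd(OAc)2, PPh3, HCO2H, Et3N, DMF, 70 °C) replaces the triflate by hydrogen, and the route is rejoined at 18.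

Step 9 (chloride for the coupling).
- Risk: the C4–Cl bond may ionise during formation or handling, with loss of an isopropyl group and collapse of the ring to a cyclobutenedione. Allylic transposition in the substitution is a second possibility.
- Fallback: it sets out from 13 and replaces the halide by an ester that only the catalyst can ionise.
- Acetylation (Ac2O, pyridine, 0 °C) should give 2,3-diisopropoxy-4-oxocyclobut-2-en-1-yl acetate F4.
- F4 is joined to stannane 11 by the allylic acetate–stannane coupling under zerovalent palladium (Pd(dba)2, LiCl, DMF, 40 °C). The route is rejoined at 15.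

Step 7 (stannylation).
- Risk: deprotonation may compete at C5 and be followed by ring opening, or the lithiated species may add to unreacted pyranone.
- Fallback: it sets out from 9 and moves to a softer metal and a halide relay.
- Zincation with TMP2Zn·2MgCl2·2LiCl (TMP = 2,2,6,6-tetramethylpiperidide; THF, −30 °C) is used. The magnesium salt ties up the carbonyl oxygen and directs the base to the carbon next to the ring oxygen. This should give bis[5-methoxy-6-(4-methoxyphenyl)-4-oxo-4H-pyran-2-yl]zinc F5.
- Iodolysis of F5 affords 6-iodo-3-methoxy-2-(4-methoxyphenyl)-4H-pyran-4-one F6.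
- Palladium-catalysed stannylation (Bu3SnSnBu3, Pd(PPh3)4, toluene, 100 °C) leads back to the route at 11.

**Further compounds**
F1 | step 11 | 4-hydroxy-2,3-diisopropoxy-4-[5-methoxy-6-(4-methoxyphenyl)-4-oxo-4H-pyran-2-yl]cyclobut-2-en-1-one (racemic) | COc1ccc(cc1)-c1oc(cc(=O)c1OC)C1(O)C(OC(C)C)=C(OC(C)C)C1=O
F2 | step 11 | 5,8-dihydroxy-6,7-diisopropoxy-3-methoxy-2-(4-methoxyphenyl)-4H-chromen-4-one | COc1ccc(cc1)-c1oc2c(O)c(OC(C)C)c(OC(C)C)c(O)c2c(=O)c1OC
F3 | step 11 | 5-hydroxy-6,7-diisopropoxy-3-methoxy-2-(4-methoxyphenyl)-4-oxo-4H-chromen-8-yl trifluoromethanesulfonate | COc1ccc(cc1)-c1oc2c(OS(=O)(=O)C(F)(F)F)c(OC(C)C)c(OC(C)C)c(O)c2c(=O)c1OC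
F4 | step 9 | 2,3-diisopropoxy-4-oxocyclobut-2-en-1-yl acetate (racemic) | CC(=O)OC1C(OC(C)C)=C(OC(C)C)C1=O
F5 | step 7 | bis[5-methoxy-6-(4-methoxyphenyl)-4-oxo-4H-pyran-2-yl]zinc | COc1ccc(cc1)-c1oc(cc(=O)c1OC)[Zn]c1cc(=O)c(OC)c(-c2ccc(OC)cc2)o1
F6 | step 7 | 6-iodo-3-methoxy-2-(4-methoxyphenyl)-4H-pyran-4-one | COc1ccc(cc1)-c1oc(I)cc(=O)c1OC
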